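**Retrosynthetic overview**

1. Feature: the tetrahydrofuran ring (O1, C2–C5) has a mirror plane through O1 and the midpoint of C3–C4. C2 and C5 carry 4-hydroxyphenyl groups and C3 and C4 carry aroyl carbons, so each half is an aryl–C(=O)–C–C(aryl)–O chain, which is a 1,3-diarylpropargyl unit one hydration level up.
2. The two aroyl groups go back (ketone ⇐ alcohol ⇐ alkene hydroboration) to a cis-2,5-diaryl-3,4-bis(arylidene)tetrahydrofuran. C3 and C4 are set last, by hydroboration and then epimerisation.
3. Key disconnection C3–C4: the bis(arylidene)tetrahydrofuran comes from reductive cyclisation of a meso bis(1,3-diarylprop-2-ynyl) ether, an ether-tethered 1,6-diyne. This is the only ring-forming step.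
4. The meso ether comes from acid-catalysed self-etherification of a racemic 1,3-diarylpropargyl alcohol, itself made from 4-benzyloxybenzaldehyde and 2,4-bis(benzyloxy)phenylacetylene (Sonogashira coupling on purchased 2,4-bis(benzyloxy)-1-bromobenzene).
5. All six phenols travel as benzyl ethers and are freed in the last step.

Key step: step 5

Assumption: the target SMILES is read as the achiral meso isomer (2R,3R,4S,5S), with the two 4-hydroxyphenyl groups on one ring face and the two 2,4-dihydroxybenzoyl groups on the other; no absolute stereocontrol is therefore needed.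

**Route**

Step 1
Reactants: 1 2,4-bis(benzyloxy)-1-bromobenzene; 2 trimethylsilylacetylene
Product: 3 {[2,4-bis(benzyloxy)phenyl]ethynyl}trimethylsilane
Conditions: PdCl2(PhCN)2 (3 mol%), [HP(t-Bu)3]BF4 (6 mol%), CuI (2 mol%), HN(i-Pr)2, 1,4-dioxane, rt to 45 °C
Reagents that add atoms: none
Why: Sonogashira coupling, in which the bulky electron-rich tri-tert-butylphosphine allows oxidative addition of the electron-rich aryl bromide under mild conditions and the silyl cap prevents a second coupling.

Step 2
Reactants: 3 {[2,4-bis(benzyloxy)phenyl]ethynyl}trimethylsilane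
Product: 4 2,4-bis(benzyloxy)-1-ethynylbenzene
Conditions: K2CO3 (0.2 equiv), MeOH–THF, rt
Reagents that add atoms: none
Why: methoxide-catalysed protodesilylation of the C(sp)–Si bond, which leaves the benzyl ethers untouched.

Step 3
Reactants: 4 2,4-bis(benzyloxy)-1-ethynylbenzene; 5 4-benzyloxybenzaldehyde
Product: 7 rac-1-(4-benzyloxyphenyl)-3-[2,4-bis(benzyloxy)phenyl]prop-2-yn-1-ol, via lithium arylacetylide 6 (not isolated)
Conditions: n-BuLi, THF, −78 °C; then 5, −78 → 0 °C; H2O
Reagents that add atoms: n-butyllithium, [Li]CCCC (lithium remains only in intermediate 6)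
Why: deprotonation of the terminal alkyne and 1,2-addition of the lithium acetylide to a non-enolisable aldehyde; the carbinol centre forms racemic, which is sufficient because the next step ionises it.

Step 4
Reactants: 7 rac-1-(4-benzyloxyphenyl)-3-[2,4-bis(benzyloxy)phenyl]prop-2-yn-1-ol (two molecules)
Product: 8 meso-bis{1-(4-benzyloxyphenyl)-3-[2,4-bis(benzyloxy)phenyl]prop-2-yn-1-yl} ether
Conditions: p-TsOH·H2O (5 mol%), 4 Å MS, CH2Cl2, 0 °C → rt; chromatographic separation of the meso ether
Reagents that add atoms: none
Why: acid-catalysed dehydrative etherification (SN1) through a propargylic cation stabilised by the 4-benzyloxyphenyl group and captured at the propargylic carbon by a second alcohol molecule; the two ether stereocentres form without control, so the meso ether is separated from its C2-symmetric diastereomer (told apart on a chiral stationary phase, where only the racemate can split), and the unwanted isomer is returned to the same acid, which re-equilibrates it through the same cation.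

Step 5
Reactants: 8 meso-bis{1-(4-benzyloxyphenyl)-3-[2,4-bis(benzyloxy)phenyl]prop-2-yn-1-yl} ether
Product: 9 cis-2,5-bis(4-benzyloxyphenyl)-3,4-bis[(Z)-2,4-bis(benzyloxy)benzylidene]tetrahydrofuran
Conditions: Pd2(dba)3·CHCl3 (2.5 mol%), P(o-tol)3 (10 mol%), AcOH (2 equiv), Et3SiH (5 equiv), toluene, rt
Reagents that add atoms: none
Why: Zerovalent palladium and acetic acid give H–Pd–OAc, which adds syn to one alkyne with palladium on the inner carbon; this vinylpalladium inserts the second alkyne syn, forming C3–C4, and the new vinylpalladium acetate is reduced by Et3SiH with retention, returning zerovalent palladium. The closest known reaction type is the palladium-hydride reductive cyclisation of 1,6-diynes to 1,2-dialkylidene five-membered rings, which is established for internal alkynes and for ether tethers. The tetrahydrofuran ring closes in the 5-exo-dig mode, the attacked alkyne keeping its outer carbon exocyclic. No stereocentre is created: the 2,5-cis relationship is carried over from the meso ether, and the (Z,Z) geometry, with each dibenzyloxyphenyl group on the side of C2 or C5 and each vinyl hydrogen pointing inward, follows from the two syn additions and the retentive Pd–C reduction. The step needs ring closure to outrun simple alkyne reduction and needs palladium on the inner alkyne carbons; the 1,6-spacing, which lets both alkynes bind one palladium, should secure both. The ether oxygen is a poor leaving group, so ionisation of the propargylic C–O bonds by zerovalent palladium is not expected at rt, and the aryl benzyl ethers are inert to this homogeneous system.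

Step 6
Reactants: 9 cis-2,5-bis(4-benzyloxyphenyl)-3,4-bis[(Z)-2,4-bis(benzyloxy)benzylidene]tetrahydrofuran
Product: 11 all-cis-2,5-bis(4-benzyloxyphenyl)-3,4-bis{[2,4-bis(benzyloxy)phenyl](hydroxy)methyl}tetrahydrofuran, via bis-borane adduct 10 (not isolated)
Conditions: BH3·THF (6 equiv), THF, 0 °C → rt; then aq NaOH, 30% H2O2, 0 °C → rt
Reagents that add atoms: borane–tetrahydrofuran, [BH3-][O+]1CCCC1 (boron remains only in intermediate 10); hydrogen peroxide, OO
Why: hydroboration–oxidation, in which boron goes to the less substituted exocyclic benzylic carbon of each trisubstituted alkene and hydride goes to C3 and C4 from the ring face opposite the two C2/C5 aryl groups (substrate control, giving the all-cis ring); the C–B bonds are oxidised with retention, and the carbinol centres fixed by the syn addition are erased in step 7.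

Step 7
Reactants: 11 all-cis-2,5-bis(4-benzyloxyphenyl)-3,4-bis{[2,4-bis(benzyloxy)phenyl](hydroxy)methyl}tetrahydrofuran
Product: 12 all-cis-(2R,3S,4R,5S)-3,4-bis[2,4-bis(benzyloxy)benzoyl]-2,5-bis(4-benzyloxyphenyl)tetrahydrofuran
Conditions: Dess–Martin periodinane (3 equiv), pyridine, CH2Cl2, 0 °C → rt
Reagents that add atoms: none
Why: Dess–Martin oxidation of the two secondary benzylic alcohols under pyridine buffering, which avoids acid that would ionise the electron-rich benzylic carbinols or cyclodehydrate the 1,4-diketone to a furan.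

Step 8
Reactants: 12 all-cis-(2R,3S,4R,5S)-3,4-bis[2,4-bis(benzyloxy)benzoyl]-2,5-bis(4-benzyloxyphenyl)tetrahydrofuran
Product: 14 (2R,3R,4S,5S)-3,4-bis[2,4-bis(benzyloxy)benzoyl]-2,5-bis(4-benzyloxyphenyl)tetrahydrofuran, via 3,4-trans diketone 13 (not isolated)
Conditions: DBU (0.5 equiv), toluene, 40 °C
Reagents that add atoms: none
Why: base-mediated epimerisation of the two ketone α-carbons through their enolates under thermodynamic control should drain the strained all-cis isomer, first at C3 and then at C4, into 14, the only isomer in which neither aroyl group is cis to an aryl group; any 13 remaining at equilibrium is separated and returned to the same conditions, and the catalytic amidine in an apolar solvent should not expel the ring oxygen, so C2 and C5 keep their cis relationship.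

Step 9
Reactants: 14 (2R,3R,4S,5S)-3,4-bis[2,4-bis(benzyloxy)benzoyl]-2,5-bis(4-benzyloxyphenyl)tetrahydrofuran
Product: 15 (2R,3R,4S,5S)-3,4-bis(2,4-dihydroxybenzoyl)-2,5-bis(4-hydroxyphenyl)tetrahydrofuran (CNP0237262.1)
Conditions: H2 (1 atm), 10% Pd/C, THF–MeOH, rt, stopped once six equivalents of H2 are taken up
Reagents that add atoms: none
Why: hydrogenolysis of the six aryl benzyl ethers on palladium should be much faster than cleavage of the ring benzylic C–O bonds or reduction of the electron-rich aryl ketones, and the neutral medium leaves all four stereocentres untouched.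

**Compound list**

1 | 2,4-bis(benzyloxy)-1-bromobenzene | Brc1ccc(OCc2ccccc2)cc1OCc1ccccc1 | starting material
2 | trimethylsilylacetylene | C#C[Si](C)(C)C | starting material
3 | {[2,4-bis(benzyloxy)phenyl]ethynyl}trimethylsilane | C[Si](C)(C)C#Cc1ccc(OCc2ccccc2)cc1OCc1ccccc1 | intermediate
4 | 2,4-bis(benzyloxy)-1-ethynylbenzene | C#Cc1ccc(OCc2ccccc2)cc1OCc1ccccc1 | intermediate
5 | 4-benzyloxybenzaldehyde | O=Cc1ccc(OCc2ccccc2)cc1 | starting material
6 | lithium [2,4-bis(benzyloxy)phenyl]acetylide (not isolated) | [Li]C#Cc1ccc(OCc2ccccc2)cc1OCc1ccccc1 | intermediate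
7 | rac-1-(4-benzyloxyphenyl)-3-[2,4-bis(benzyloxy)phenyl]prop-2-yn-1-ol (racemic, no stereodescriptor) | OC(C#Cc1ccc(OCc2ccccc2)cc1OCc1ccccc1)c1ccc(OCc2ccccc2)cc1 | intermediate
8 | meso-bis{1-(4-benzyloxyphenyl)-3-[2,4-bis(benzyloxy)phenyl]prop-2-yn-1-yl} ether | c1ccccc1COc1ccc(c(OCc2ccccc2)c1)C#C[C@H](c1ccc(OCc2ccccc2)cc1)O[C@H](c1ccc(OCc2ccccc2)cc1)C#Cc1ccc(OCc2ccccc2)cc1OCc1ccccc1 | intermediate
9 | cis-2,5-bis(4-benzyloxyphenyl)-3,4-bis[(Z)-2,4-bis(benzyloxy)benzylidene]tetrahydrofuran (meso) | c1ccccc1COc1ccc(c(OCc2ccccc2)c1)/C=C1/C(=C/c2ccc(OCc3ccccc3)cc2OCc2ccccc2)[C@@H](c2ccc(OCc3ccccc3)cc2)O[C@H]1c1ccc(OCc2ccccc2)cc1 | intermediate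
10 | all-cis-2,5-bis(4-benzyloxyphenyl)-3,4-bis{[2,4-bis(benzyloxy)phenyl](dihydroboryl)methyl}tetrahydrofuran (not isolated) | B[C@@H](c2ccc(OCc3ccccc3)cc2OCc2ccccc2)[C@H]1[C@@H]([C@H](B)c2ccc(OCc3ccccc3)cc2OCc2ccccc2)[C@@H](c2ccc(OCc3ccccc3)cc2)O[C@H]1c1ccc(OCc2ccccc2)cc1 | intermediate
11 | all-cis-2,5-bis(4-benzyloxyphenyl)-3,4-bis{[2,4-bis(benzyloxy)phenyl](hydroxy)methyl}tetrahydrofuran (meso; carbinol carbons as fixed by syn addition) | O[C@@H](c2ccc(OCc3ccccc3)cc2OCc2ccccc2)[C@H]1[C@@H]([C@H](O)c2ccc(OCc3ccccc3)cc2OCc2ccccc2)[C@@H](c2ccc(OCc3ccccc3)cc2)O[C@H]1c1ccc(OCc2ccccc2)cc1 | intermediate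
12 | all-cis-(2R,3S,4R,5S)-3,4-bis[2,4-bis(benzyloxy)benzoyl]-2,5-bis(4-benzyloxyphenyl)tetrahydrofuran (meso) | O=C(c2ccc(OCc3ccccc3)cc2OCc2ccccc2)[C@H]1[C@@H](C(=O)c2ccc(OCc3ccccc3)cc2OCc2ccccc2)[C@@H](c2ccc(OCc3ccccc3)cc2)O[C@H]1c1ccc(OCc2ccccc2)cc1 | intermediate
13 | rac-(2R,3R,4R,5S)-3,4-bis[2,4-bis(benzyloxy)benzoyl]-2,5-bis(4-benzyloxyphenyl)tetrahydrofuran (2,3-trans, 3,4-trans, 4,5-cis; racemic, one enantiomer drawn; not isolated) | O=C(c2ccc(OCc3ccccc3)cc2OCc2ccccc2)[C@@H]1[C@@H](C(=O)c2ccc(OCc3ccccc3)cc2OCc2ccccc2)[C@@H](c2ccc(OCc3ccccc3)cc2)O[C@H]1c1ccc(OCc2ccccc2)cc1 | intermediate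
14 | (2R,3R,4S,5S)-3,4-bis[2,4-bis(benzyloxy)benzoyl]-2,5-bis(4-benzyloxyphenyl)tetrahydrofuran (meso; 2,3-trans, 3,4-cis, 4,5-trans) | O=C(c2ccc(OCc3ccccc3)cc2OCc2ccccc2)[C@@H]1[C@H](C(=O)c2ccc(OCc3ccccc3)cc2OCc2ccccc2)[C@@H](c2ccc(OCc3ccccc3)cc2)O[C@H]1c1ccc(OCc2ccccc2)cc1 | intermediate
15 | (2R,3R,4S,5S)-3,4-bis(2,4-dihydroxybenzoyl)-2,5-bis(4-hydroxyphenyl)tetrahydrofuran, CNP0237262.1 | O=C(c1ccc(O)cc1O)[C@@H]1[C@H](C(=O)c2ccc(O)cc2O)[C@@H](c2ccc(O)cc2)O[C@H]1c1ccc(O)cc1 | target

**Totals and risks**

Total step count: 9.
Longest linear sequence: 9 steps (steps 1–9, from bromide 1 to 15; the aldehyde 5 enters as purchased).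

The three steps most likely to fail:

Step 5 (key step). The palladium hydride may add to an alkyne in the orientation that cannot close the five-membered ring, and the vinylpalladium is then reduced by the silane, so that semi-reduction to Z-alkenes competes with ring closure; the crowded second insertion may also be slow. The fallback sets out from 8 and comes back at 9. It is a hydrogen-mediated reductive cyclisation with a cationic rhodium catalyst: [Rh(cod)2]OTf and rac-BINAP under H2 (1 atm) in 1,2-dichloroethane at rt. The two alkynes are first coupled oxidatively on rhodium to a rhodacyclopentadiene, which forms C3–C4, and hydrogen then cleaves the two Rh–C bonds with retention. No metal hydride adds to a lone alkyne, and neither acid nor silane is present. The same (Z,Z)-diene 9 should result, and this fallback makes no new compound (F0).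

Step 8. The equilibrium may remain largely at 13, in which one aroyl group is still cis to an aryl group. Under more forcing base the enolate may expel the ring oxygen from C2 or C5 (β-elimination and re-addition), which would scramble C2/C5 or lead on to retro-aldol fragmentation. The fallback sets out from 12 and comes back at 14, and it inverts the aryl-bearing carbons instead of the aroyl-bearing ones. BF3·OEt2 in CH2Cl2 at −40 → 0 °C should ionise the C2–O and C5–O bonds reversibly to 4-benzyloxybenzylic cations that are recaptured by the ring oxygen, the known Lewis-acid epimerisation of 2-aryltetrahydrofurans. The ketones are not enolised under these aprotic conditions, so C3 and C4 stay cis. With that relationship locked, the arrangement with each aryl group trans to its neighbouring aroyl group is reached once both C2 and C5 have inverted. The path runs through the mono-inverted isomer rac-(2S,3S,4R,5S)-3,4-bis[2,4-bis(benzyloxy)benzoyl]-2,5-bis(4-benzyloxyphenyl)tetrahydrofuran F1 to 14, which is the same meso compound because moving both aryl groups of 12 to the other face equals moving both aroyl groups. The temperature is kept low to hold back cyclodehydration of the 1,4-diketone.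

Step 4. The propargylic cation may be diverted into Meyer–Schuster rearrangement to the enone or into Friedel–Crafts alkylation of the electron-rich dibenzyloxyphenyl ring, and the meso and C2-symmetric ethers may be hard to separate at this molecular size. The fallback sets out from 5 and comes back at 8, and it forms the ether before the dioxygenated ring is present. Addition of ethynylmagnesium bromide to 5 (THF, 0 °C) should give rac-1-(4-benzyloxyphenyl)prop-2-yn-1-ol F2. The same acid-catalysed etherification, now on a substrate with no nucleophilic arene and a less delocalised cation, should give, after crystallisation or chromatography, meso-bis[1-(4-benzyloxyphenyl)prop-2-yn-1-yl] ether F3. A twofold Sonogashira coupling of F3 with two equivalents of bromide 1 (PdCl2(PhCN)2, [HP(t-Bu)3]BF4, CuI, HN(i-Pr)2, 1,4-dioxane, rt, oxygen excluded to suppress alkyne homocoupling) then returns to 8.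

Further compounds
F0 | step 5 | none | none
F1 | step 8 | rac-(2S,3S,4R,5S)-3,4-bis[2,4-bis(benzyloxy)benzoyl]-2,5-bis(4-benzyloxyphenyl)tetrahydrofuran (2,3-trans, 3,4-cis, 4,5-cis; one enantiomer drawn) | O=C(c2ccc(OCc3ccccc3)cc2OCc2ccccc2)[C@H]1[C@@H](C(=O)c2ccc(OCc3ccccc3)cc2OCc2ccccc2)[C@@H](c2ccc(OCc3ccccc3)cc2)O[C@@H]1c1ccc(OCc2ccccc2)cc1
F2 | step 4 | rac-1-(4-benzyloxyphenyl)prop-2-yn-1-ol | OC(C#C)c1ccc(OCc2ccccc2)cc1
F3 | step 4 | meso-bis[1-(4-benzyloxyphenyl)prop-2-yn-1-yl] ether | C#C[C@H](c1ccc(OCc2ccccc2)cc1)O[C@H](c1ccc(OCc2ccccc2)cc1)C#C
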